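Take Wednesday's run at its last reading: after 120 s with 0.27 M of nucleophile charged, 51.0% of the electrophile is left. Sunday's run charged twice that nucleophile and has 27.2% left at the same time.

common to all: electrophile 0.17 M

| flask | nucleophile | solid base | remark | time |
|---|---|---|---|---|
| Wednesday's | 0.27 M | 0.51 M | run made earlier |  |
| Sunday's | 0.53 M | 0.51 M | run made earlier |  |
| alpha | 0.310 M | 0.510 M |  | 2.0 min |
| delta | 0.690 M | 0.510 M |  | 2.0 min |
| theta | 0.460 M | 0.510 M |  | 2.0 min |

- Wednesday's (time / s: electrophile / %, target / %): 15.0: 90.1, 6.5; 40.0: 76.3, 11.1; 80.0: 61.3, 10.4; 120: 51.0, 8.6
- Sunday's (time / s: electrophile / %, target / %): 30.0: 68.2, 18.5; 60.0: 48.9, 19.2; 90.0: 34.2, 15.7; 120: 27.2, 13.4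

(scatter of a reading: 0.5 percentage points)

- a species is counted by the electrophile in it: one side product counts as two
- given per volume of solution although it is solid: solid base
- reactions considered so far: electrophile + nucleophile -> acid set free + target; nucleophile + acid set free <-> protonated nucleophile; acid set free + free base <-> salt of the base; solid base <-> free base; electrophile + target -> side product; target -> over-reaction product
- at the start none of the solid base is in solution

- part of the electrophile that has reacted at the end, alpha
- part of the electrophile that has reacted at the end, delta
- part of the electrophile that has reacted at the end, theta
- what raising the concentration of nucleophile from its lowest to its highest value here does to the part of the electrophile that has reacted (changes below 5 percentage points count as none) (it rises / no change / it falls)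

Call k the decay coefficient: the natural logarithm of charged over remaining electrophile, divided by nucleophile charge and time. This treats the electrophile as pseudo-first-order, with the rate taken in proportion to the nucleophile charge. Wednesday's run gives 0.0208 M⁻¹ s⁻¹ and Sunday's 0.0205 M⁻¹ s⁻¹; carry their mean, 0.0206 M⁻¹ s⁻¹, the decay coefficient.

Before using it, ask what it needs. Time needs care: at 40.0 s, Wednesday's run reads 0.0250 M⁻¹ s⁻¹, higher than at its end, so use k at 2.0 min, the time it was read and the time asked. In this formula nucleophile charge and k enter as a product, so an error of a given share in either counts equally; time stands in the same product, but k shifts with time in Wednesday's run, so an error in time can't be reckoned the same way. The two runs differ by 1.51% in k, which moves theta by 0.55 percentage points. Electrophile and solid base were the same in both runs, so these readings cannot show what they do.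

Now reckon: alpha 53.6%, theta 68.0%, delta 81.9%. The forecast says “the reaction is close to first order in nucleophile” and gives 53.5%, 68.3% and 82.5%, a little above this reckoning at delta, and for the trend, it rises.

The flasks give 53.8% for alpha, 68.5% for theta and 82.9% for delta, and it rises by 29 points.

    electrophile + nucleophile → acid set free + target (k = 0.0250 M⁻¹ s⁻¹)
    nucleophile + acid set free ⇌ protonated nucleophile, settled at all times (K = 220 M⁻¹)
    acid set free + free base ⇌ salt of the base, settled at all times (K = 660 M⁻¹)
    solid base ⇌ free base, rate k4*(cs4 - [free base]) while solid is left; crystals form when [free base] > cs4 (solubility = 0.0620 M, k = 0.00790 s⁻¹)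
    electrophile + target → side product (k = 0.0480 M⁻¹ s⁻¹)
    target → over-reaction product (k = 0.0240 s⁻¹)

With everything else held, theta moves by 5 points when its nucleophile drops to 0.403 M; k at that charge gives 63.1%, which is 4.9 points below the reckoned theta.

Take the neighbour of delta with 0.43 M of electrophile, more than either run held: k has no electrophile term, so it again gives 81.9%. That flask gives 74.6%, lower by 7.3 points, so at that electrophile charge this reckoning misses.

All runs come from a simulation with constants of no real substance; noise was put on by code.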